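(The earlier runs and the new flask were computed with made-up constants; noise was put on by code.)

It is easy to take the end of the left-handed substrate for the end of the flask. In the west run it read 0.2% after 6.00 h, yet left-handed product went on from 28.6% to 50.6%, about half of the charge.

| setting | north-east | south-east | west | midnight | winter | dawn | noon |
|---|---|---|---|---|---|---|---|
| left-handed substrate | 0.15 M | 0.33 M | 0.22 M | 0.22 M | 0.22 M | 0.22 M | 0.22 M |
| right-handed substrate | 0.15 M | 0.33 M | 0.22 M | 0.22 M | 0.22 M | 0.22 M | 0.22 M |
| gas | 47 mM (held) | 47 mM (held) | 47 mM (held) | 47 mM (held) | 47 mM (held) | 47 mM (held) | 47 mM (held) |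
| free catalyst | 2.6 mM | 2.6 mM | 3.9 mM | 2.6 mM | 2.6 mM | 2.6 mM | 2.6 mM |
| temperature | 65 °C | 100 °C | 65 °C | 130 °C | 110 °C | 70 °C | 90 °C |
| remark | run made earlier | run made earlier | run made earlier |  |  |  |  |
| time |  |  |  | 6.0 h | 6.0 h | 6.0 h | 6.0 h |

| run | time / h | left-handed product / % | left-handed substrate / % |
|---|---|---|---|
| north-east | 12.0 | 30.6 | 0.4 |
| north-east | 25.0 | 37.0 | 0.3 |
| north-east | 40.0 | 42.5 | 0 |
| north-east | 50.0 | 43.9 | 2.5 |
| north-east | 60.0 | 45.0 | 0.2 |
| north-east | 72.0 | 47.1 | 0 |
| north-east | 96.0 | 49.1 | 0 |
| south-east | 1.00 | 17.3 | 16.4 |
| south-east | 2.00 | 26.7 | 1.1 |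
| south-east | 3.00 | 28.6 | 0 |
| south-east | 4.00 | 30.6 | 0.1 |
| south-east | 6.00 | 33.9 | 0.7 |
| south-east | 12.0 | 38.6 | 0 |
| south-east | 20.0 | 47.6 | 0.4 |
| west | 6.00 | 28.6 | 0.2 |
| west | 12.0 | 32.6 | 0 |
| west | 25.0 | 39.2 | 0.5 |
| west | 50.0 | 45.8 | 0 |
| west | 96.0 | 50.6 | 0 |

(standard deviation of a reading: 1 percentage point)

- free catalyst is single-handed; left-handed substrate and right-handed substrate are mirror images of each other, charged as a racemate, each of them at the stated concentration
- at the start none of the gas is in solution

1. which flask leads in amount of left-handed product, in percent of the left-handed substrate and right-handed substrate together charged ("all alike" within 1.5 percentage points) (midnight / winter / dawn / noon / all alike)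
2. how much left-handed product is there at the end, in percent of the left-handed substrate and right-handed substrate together charged: midnight
3. how much left-handed product is there at the end, in percent of the left-handed substrate and right-handed substrate together charged: winter
4. how much left-handed product is there at the end, in percent of the left-handed substrate and right-handed substrate together charged: dawn
5. how much left-handed product is there at the end, in percent of the left-handed substrate and right-handed substrate together charged: noon

So I followed the gap, half the charge minus left-handed product, in powers of ten. Its slope D, in decades per hour, treats the tail as a pseudo-first-order drain, and I scaled it by the charges: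

κ = D · [left-handed substrate] / [free catalyst]

gap(t) = gap(start) · ten^(−D t)

Catalyst came first. By hand, if D follows catalyst over substrate, κ stays put at one temperature. At 65 °C the west run gave 0.907 /h and the north-east run 0.794 /h, but these two runs hold nearly the same ratio of free catalyst to left-handed substrate, 0.0177 against 0.0173, so the pair does not test the scaling, and I used it as an assumption.

Temperature came next. By hand, a hotter flask drains faster. The south-east run, read from 3.00 h to 20.0 h, gave a drain number κ at 100 °C of 7.09 /h, which is 0.893 decades higher than in the west run. I took no climb past that run, so my figure for a hotter flask is an estimate from that one κ, not a bound.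

Time came last, as the exponent. Running the west gap back to its start gave 27 percentage points. Over 6.0 h I then put midnight, with the κ of the south-east run, at about 41.6%, more than the 27.0% for dawn with the κ of the west run, and since I expected a hotter flask to drain faster, I named midnight to lead.

The forecast, “Treating the drain as first-order towards 50%”, named midnight and gave 48% for midnight, 42% for winter, 26% for dawn and 33.5% for noon. Unlike my estimate, it carried the temperature climb on to midnight.

The flasks gave 41.9% for midnight, 37.3% for winter, 27.5% for dawn and 32.1% for noon, so midnight led, and the forecast for midnight stood 6.1 points too high.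

    reagent + catalyst intermediate B → free catalyst + right-handed product (k = 1.50 /M/min, Ea = 74.0 kJ/mol)
    left-handed product ⇌ right-handed product (k = 0.0120 /min, Ea = 104 kJ/mol)
    reagent + catalyst intermediate A → free catalyst + left-handed product (k = 42.0 /M/min, Ea = 72.0 kJ/mol)
    free catalyst + left-handed substrate ⇌ catalyst intermediate A (K = 13.0 /M, k = 2400 /M/min, Ea = 37.0 kJ/mol, ΔH = −9.00 kJ/mol)
    gas ⇌ reagent, rate k5*(csat - [reagent]) (kL = 0.100 /min)
    free catalyst + right-handed substrate ⇌ catalyst intermediate B (K = 5.60 /M, k = 320 /M/min, Ea = 66.0 kJ/mol, ΔH = −46.0 kJ/mol)
    (constants at 70 °C)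

Midnight's own gap of 8.1 points gave a drain number of 7.28 /h, close to the 7.09 /h read from the south-east run. The neighbouring flask is midnight with 6.5 × 10⁻⁴ M of free catalyst, a quarter of the charge. With 7.09 /h its drain came to 0.0210 /h, so 0.126 decades in 6.0 h, and I reckoned 29.8% left-handed product. That neighbouring flask gave 31.3%.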